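**Retrosynthetic overview**

1. C10 and the two acyclic fragments: 1 + 2 → 3 (asymmetric conjugate alkynylation); 4 + 5 + 6 → (7, 8) → 9 (allylboronate).
2. Ring A (γ-lactone) first: 3 + 9 → (10) → 11 by allylboration (C7–C8) and lactone C–O closure; desilylation gives 12.
3. Ring B (cycloheptene) second: 12 + 13 → (14) → 15 (8-epi-xanthatin) by enyne ring-closing/cross metathesis.
4. Oxirane (C–O) on the monomer: 15 → 16 (1β,5β-epoxide), which can act only as dienophile.
5. Ring C third by [4+2] union 15 + 16 → 17 (C5–C13′, C3–C11′); last and key, the C1–O bond with 1,3-shift of the alkene, 17 → (18) → 19 (target).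

Assumption: xanthane numbering (C1–C15) is used for each C15 unit, primed for the epoxide-bearing unit; α/β refer to H7 = α.
Assumption: in steps 1 and 3 the catalyst antipode named is the one expected by analogy with simple substrates; the other antipode is used if the sense proves opposite.

**Step 1**
Reactants: 1 (E)-but-2-enal; 2 ethynyltri(propan-2-yl)silane
Product: 3 (3S)-3-methyl-5-[tri(propan-2-yl)silyl]pent-4-ynal
Conditions: [Rh(OAc)(C2H4)2]2 (2.5 mol%), (R)-DTBM-SEGPHOS (6 mol%), MeOH, 40 °C
Reagents that add atoms: none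
Why: Rhodium-catalysed asymmetric conjugate alkynylation of an enal, in which the bulky silyl group suppresses alkyne dimerisation and the chiral bisphosphine–rhodium alkynyl adds to one enantioface to set C10 (S).

**Step 2**
Reactants: 4 methyl prop-2-ynoate; 5 allylmagnesium bromide; 6 2-(iodomethyl)-4,4,5,5-tetramethyl-1,3,2-dioxaborolane
Product: 9 methyl (2E)-2-[(4,4,5,5-tetramethyl-1,3,2-dioxaborolan-2-yl)methyl]hexa-2,5-dienoate, via allylcopper 7 (not isolated), via alkenylcopper 8 (not isolated)
Conditions: 5, CuBr·SMe2 (1.0 equiv), THF, −78 °C; then 4, −78 °C; then 6, DMPU, −78 → 0 °C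
Reagents that add atoms: none
Why: Syn carbocupration of the ynoate by 7 puts allyl and copper cis in 8, and alkylation of 8 by the iodomethylboronate goes with retention, so allyl ends cis to CH2B (Hall-type three-component carbocupration/borylmethylation).

**Step 3**
Reactants: 3 (3S)-3-methyl-5-[tri(propan-2-yl)silyl]pent-4-ynal; 9 the allylboronate
Product: 11 (4R,5R)-3-methylidene-5-{(2S)-2-methyl-4-[tri(propan-2-yl)silyl]but-3-yn-1-yl}-4-(prop-2-en-1-yl)oxolan-2-one, via borate 10 (not isolated)
Conditions: (S)-TRIP [(S)-3,3′-bis(2,4,6-triisopropylphenyl)-1,1′-binaphthyl-2,2′-diyl hydrogen phosphate] (5 mol%), 4 Å MS, toluene, −30 °C → rt; then p-TsOH·H2O (20 mol%), rt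
Reagents that add atoms: none
Why: Chiral-phosphoric-acid-catalysed allylboration through a closed Zimmerman–Traxler chair, in which the catalyst selects the aldehyde Si face (C8 R) and the allyl group cis to CH2B sits axial to give the syn adduct (C7 R), which lactonises under acid to the cis lactone.

**Step 4**
Reactants: 11 the silylated lactone
Product: 12 (4R,5R)-3-methylidene-5-[(2S)-2-methylbut-3-yn-1-yl]-4-(prop-2-en-1-yl)oxolan-2-one
Conditions: TBAF (1.2 equiv), AcOH (1.2 equiv), THF, 0 °C
Reagents that add atoms: none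
Why: Fluoride-induced protodesilylation of the alkynylsilane, buffered with acetic acid to spare the α-methylene lactone; no stereocentre is touched.

**Step 5**
Reactants: 12 the enyne lactone; 13 but-3-en-2-one
Product: 15 8-epi-xanthatin, via triene 14 (not isolated)
Conditions: second-generation Hoveyda–Grubbs catalyst RuCl2(H2IMes)(=CH-C6H4-2-O-i-Pr) (10 mol%), 13 (10 equiv), CH2Cl2, 40 °C
Reagents that add atoms: none
Why: Domino ring-closing enyne metathesis (exo mode, closing ring B with C1=C5 and a 1-vinyl group) followed by E-selective cross metathesis with the enone; no stereocentre is formed.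

**Step 6**
Reactants: 15 8-epi-xanthatin
Product: 16 8-epi-xanthatin 1β,5β-epoxide
Conditions: DMDO (1.1 equiv), acetone, −20 → 0 °C
Reagents that add atoms: dimethyldioxirane, CC1(C)OO1
Why: Electrophilic dioxirane epoxidation of the only electron-rich alkene (C1=C5), under substrate control: with the C10 methyl pseudo-axial (A(1,2) strain with the C1 side chain) ring B folds C7–C9 under the α face, so oxygen is expected on the β face, setting C1 (R) and C5 (R), with any α-epoxide removed by chromatography.

**Step 7**
Reactants: 15 8-epi-xanthatin (diene); 16 8-epi-xanthatin 1β,5β-epoxide (dienophile)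
Product: 17 endo [4+2] heterodimer with cyclohexene ring C (C1=C2)
Conditions: 16 (3 equiv), BHT (5 mol%), toluene (2 M), 85 °C; 15 added by syringe pump over 12 h, then 24 h; excess 16 recovered
Reagents that add atoms: none
Why: Intermolecular Diels–Alder reaction of the C5=C1–C2=C3 diene of 15 with the α-methylene lactone of 16 (which has no diene and cannot self-dimerise), in which the acrylate β-carbon C13′ bonds to the diene terminus C5 remote from the acetyl group, and the endo transition state, approach to the lactone face anti to its cis-fused seven-membered ring and to the β face of the diene set C5 (H α), C3 (H α, acetyl β) and spiro C11′ (S).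

**Step 8**
Reactants: 17 the heterodimer
Product: 19 CNP0177598.1 (target), via hydroxy selenide 18 (not isolated)
Conditions: (PhSe)2 (10 mol%), 2,4,6-tris(4-methoxyphenyl)pyrylium tetrafluoroborate (5 mol%), air, 465 nm LEDs, MeCN/H2O (9:1), rt
Reagents that add atoms: water, O
Why: Proposed new method: photo-aerobic selenium-π-acid catalysed anti-hydroxylative 1,3-transposition with water as nucleophile, in which photo-oxidised (PhSe)2 delivers PhSe+ to the α face of the only electron-rich alkene C1=C2 (the β face of ring C carries the C3 acetyl and the endo lactone carbonyl), water opens the seleniranium ion at tertiary C1 from the β face to give 18 and so sets the C1 carbinol trans to H5 (a suprafacial oxygen-ene reaction would give the C1 epimer), and photo-aerobic oxidation of the selenide then triggers syn elimination with the cis H3 (α to the ketone) to give the conjugated C2=C3 enone and return the catalyst; the closest known reactions are the diselenide/persulfate conversion of β,γ-unsaturated esters into γ-hydroxy-α,β-unsaturated esters and photo-aerobic selenium-catalysed allylic esterification.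

**Compound list**

1 | (E)-but-2-enal (crotonaldehyde) | C/C=C/C=O | starting material
2 | ethynyltri(propan-2-yl)silane | C#C[Si](C(C)C)(C(C)C)C(C)C | starting material
3 | (3S)-3-methyl-5-[tri(propan-2-yl)silyl]pent-4-ynal | O=CC[C@H](C)C#C[Si](C(C)C)(C(C)C)C(C)C | intermediate
4 | methyl prop-2-ynoate | C#CC(=O)OC | starting material
5 | allylmagnesium bromide | C=CC[Mg]Br | starting material
6 | 2-(iodomethyl)-4,4,5,5-tetramethyl-1,3,2-dioxaborolane | ICB1OC(C)(C)C(C)(C)O1 | starting material
7 | allylcopper (prop-2-en-1-ylcopper) | C=CC[Cu] | intermediate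
8 | methyl (2Z)-2-cuprio-hexa-2,5-dienoate (alkenylcopper, allyl cis to Cu) | C=CC/C=C(\[Cu])C(=O)OC | intermediate
9 | methyl (2E)-2-[(4,4,5,5-tetramethyl-1,3,2-dioxaborolan-2-yl)methyl]hexa-2,5-dienoate (allyl cis to CH2B) | C=CC/C=C(\CB1OC(C)(C)C(C)(C)O1)C(=O)OC | intermediate
10 | pinacol borate of methyl (3R,4R,6S)-4-hydroxy-6-methyl-2-methylidene-3-(prop-2-en-1-yl)-8-[tri(propan-2-yl)silyl]oct-7-ynoate | C=C(C(=O)OC)[C@@H](CC=C)[C@H](OB1OC(C)(C)C(C)(C)O1)C[C@H](C)C#C[Si](C(C)C)(C(C)C)C(C)C | intermediate
11 | (4R,5R)-3-methylidene-5-{(2S)-2-methyl-4-[tri(propan-2-yl)silyl]but-3-yn-1-yl}-4-(prop-2-en-1-yl)oxolan-2-one (cis lactone) | C=C1C(=O)O[C@H](C[C@H](C)C#C[Si](C(C)C)(C(C)C)C(C)C)[C@@H]1CC=C | intermediate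
12 | (4R,5R)-3-methylidene-5-[(2S)-2-methylbut-3-yn-1-yl]-4-(prop-2-en-1-yl)oxolan-2-one | C=C1C(=O)O[C@H](C[C@H](C)C#C)[C@@H]1CC=C | intermediate
13 | but-3-en-2-one (methyl vinyl ketone) | C=CC(C)=O | starting material
14 | (3aR,7S,8aR)-6-ethenyl-7-methyl-3-methylidene-3,3a,4,7,8,8a-hexahydro-2H-cyclohepta[b]furan-2-one | C=C1C(=O)O[C@@H]2C[C@H](C)C(C=C)=CC[C@H]12 | intermediate
15 | 8-epi-xanthatin, (3aR,7S,8aR)-7-methyl-3-methylidene-6-[(1E)-3-oxobut-1-en-1-yl]-3,3a,4,7,8,8a-hexahydro-2H-cyclohepta[b]furan-2-one | C=C1C(=O)O[C@@H]2C[C@H](C)C(/C=C/C(C)=O)=CC[C@H]12 | intermediate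
16 | 8-epi-xanthatin 1β,5β-epoxide, (1R,5R,7R,8R,10S), cis lactone, oxirane on the face of the C10 methyl | C=C1C(=O)O[C@@H]2C[C@H](C)[C@]3(/C=C/C(C)=O)O[C@@H]3C[C@H]12 | intermediate
17 | endo [4+2] heterodimer, (3S,5S,7R,8R,10S,11′S,1′R,5′R,7′R,8′R,10′S): ring C is a cyclohexene (C1=C2) closed by C5–C13′ and C3–C11′; H3 and H5 cis (α), 3-acetyl β, spiro C11′ with lactone C=O β and C7′ α | C=C1C(=O)O[C@@H]2C[C@H](C)C3=C[C@H](C(C)=O)[C@@]4(C[C@@H]3C[C@H]12)C(=O)O[C@@H]1C[C@H](C)[C@]2(/C=C/C(C)=O)O[C@@H]2C[C@@H]14 | intermediate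
18 | 1β-hydroxy-2α-(phenylselanyl) adduct of 17 (OH and SePh trans; H3 α, cis to Se) | C=C1C(=O)O[C@@H]2C[C@H](C)[C@@]3(O)[C@@H]([Se]c5ccccc5)[C@H](C(C)=O)[C@@]4(C[C@@H]3C[C@H]12)C(=O)O[C@@H]1C[C@H](C)[C@]2(/C=C/C(C)=O)O[C@@H]2C[C@@H]14 | intermediate
19 | CNP0177598.1, (1S,5S,7R,8R,10S,11′S,1′R,5′R,7′R,8′R,10′S): as 17 but with 1β-OH (trans to H5) and C2=C3 conjugated to the 3-acetyl group | C=C1C(=O)O[C@@H]2C[C@H](C)[C@@]3(O)C=C(C(C)=O)[C@@]4(C[C@@H]3C[C@H]12)C(=O)O[C@@H]1C[C@H](C)[C@]2(/C=C/C(C)=O)O[C@@H]2C[C@@H]14 | target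

**Totals and risks**

Total step count: 8. Longest linear sequence: 7 (steps 1, 3, 4, 5, 6, 7, 8; step 2 is the side branch).

The three steps most likely to fail are steps 6, 7 and 8.

Step 6 may fail on face selectivity, because an undirected epoxidation of a flexible cycloheptene is not secured by precedent on this substrate. The fallback sets out from 15 and comes back at 16 and replaces substrate control by catalyst control: Shi epoxidation with the D-fructose-derived ketone (30 mol%), KHSO5 (as Oxone), K2CO3, MeCN/dimethoxymethane/aqueous buffer, 0 °C. The spiro transition state that gives (R,R)-oxides from 1-arylcycloalkenes predicts the (1R,5R), that is β, epoxide. This fallback makes no new compound (F0).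

Step 7 may fail on cross- versus homo-dimerisation and on endo/exo or facial selectivity. The fallback sets out from 15 and comes back at 19 and moves the epoxidation to the end. Heating 15 alone (neat, 80 °C), where only one type of adduct can form, gives the endo homodimer F1. The hydroxylative transposition of step 8 (or its fallback) at the isolated C1=C2 alkene then gives the 1β-hydroxy enone F2. DMDO finally epoxidises the only remaining electron-rich alkene, C1′=C5′, to give 19.

Step 8 is the proposed new step; its risks are the face of selenium delivery on a hindered alkene and competing photo-oxidation. The fallback uses known chemistry, sets out from 17 and comes back at 19: copper-catalysed vinylogous aerobic oxidation with Cu(OTf)2 (10 mol%), 1,1,3,3-tetramethylguanidine (20 mol%), air, DMSO, rt. The base removes the doubly activated H3, and the extended dienolate takes up O2 at the γ-carbon C1 anti to the axial H5 to give the C1 β-hydroperoxide F3, which PPh3 reduces in the same flask to 19.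

**Further compounds**

F0 | step 6 | none | none
F1 | step 7 | endo [4+2] homodimer of 8-epi-xanthatin (as 17 with C1′=C5′ in place of the oxirane) | C=C1C(=O)O[C@@H]2C[C@H](C)C3=C[C@H](C(C)=O)[C@@]4(C[C@@H]3C[C@H]12)C(=O)O[C@@H]1C[C@H](C)C(/C=C/C(C)=O)=CC[C@@H]14
F2 | step 7 | 1β-hydroxy-2-ene homodimer (as 19 with C1′=C5′ in place of the oxirane) | C=C1C(=O)O[C@@H]2C[C@H](C)[C@@]3(O)C=C(C(C)=O)[C@@]4(C[C@@H]3C[C@H]12)C(=O)O[C@@H]1C[C@H](C)C(/C=C/C(C)=O)=CC[C@@H]14
F3 | step 8 | C1 β-hydroperoxide (as 19 with OOH in place of OH) | C=C1C(=O)O[C@@H]2C[C@H](C)[C@@]3(OO)C=C(C(C)=O)[C@@]4(C[C@@H]3C[C@H]12)C(=O)O[C@@H]1C[C@H](C)[C@]2(/C=C/C(C)=O)O[C@@H]2C[C@@H]14
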